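**Plan**

- Retrosynthesis: the benzyl ether and the C2–CH2 bond of the acetate arm are cut first (C2 anion plus oxirane). Then come the C7–O bond (a C7–H phenol oxidised through the 4,7-quinone), the C5–C6 bond of the benzene ring (aldol), the acetyl C–CH3 bond (MeLi on a lactone), the furfurylic CH2–CH(O)Ar bond (lateral aldol of a 2-methyl-3-furoate) and last the furan ring (Feist–Benary).
- Enabling feature: in the benzene ring of the benzofuran, C5 carries H and C6 the aryl group, and both sit between oxygen-bearing C4 and C7. C4 with C5 maps onto an acetyl group on C3a, and C6 with C7 onto an aroylmethyl arm on C7a. C5–C6 is therefore an aldol bond, and the dehydrated adduct is the keto tautomer of the C4 phenol.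
- Forward order: furan ring (step 1); aroylmethyl arm and methyl ketone on neighbouring furan carbons (steps 2–4); benzene ring by aldol benzannulation, completing the benzofuran (step 5); C7 oxygen and both methyl ethers (steps 6–7); C2 acetate arm (steps 8–10); debenzylation (step 11). The sequence is linear.
- Stereochemistry: the target has no stereocentre. The racemic centres that appear in 3, 7–10 and 12 are erased by dehydration, oxidation or aromatisation.

Key step: step 5

Remark: organolithium steps are quenched with aqueous NH4Cl, so lithium leaves as LiCl; hydroxy ketone 10 is drawn open-chain although part of it may exist as its cyclic hemiketal.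

**Route**

Step 1
Reactants: 1 ethyl acetoacetate; 2 chloroacetone
Product: 4 ethyl 2,4-dimethylfuran-3-carboxylate, via hydroxydihydrofuran 3 (not isolated)
Conditions: pyridine, rt → 50 °C; then 2 M HCl, 60 °C
Reagents that add atoms: none
Why: Feist–Benary furan synthesis: the acetoacetate carbon adds to the ketone of 2, the enol oxygen displaces chloride to close hydroxydihydrofuran 3, and acid-promoted loss of water aromatises it, which puts the methyl group of 2 on C4 and leaves C5 as C–H.

Step 2
Reactants: 4 ethyl 2,4-dimethylfuran-3-carboxylate; 5 4-(benzyloxy)benzaldehyde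
Product: 8 racemic 6-[4-(benzyloxy)phenyl]-3-methyl-6,7-dihydro-4H-furo[3,2-c]pyran-4-one, via lithiomethyl furoate 6 (not isolated), via lithium alkoxide adduct 7 (not isolated)
Conditions: LiN(i-Pr)2 (LDA, 1.1 equiv), THF, −78 °C; then 5, −78 → 0 °C; aq NH4Cl
Reagents that add atoms: none
Why: Lateral (vinylogous) lithiation followed by aldol addition and lactonisation, the furan counterpart of the toluate-to-dihydroisocoumarin reaction: only the 2-methyl anion is delocalised into the ester, so 6 should form selectively and add to the non-enolisable aldehyde 5, and alkoxide 7 closes the six-membered lactone with loss of ethoxide; the new carbinol centre is racemic and is removed in step 4.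

Step 3
Reactants: 8 racemic 6-[4-(benzyloxy)phenyl]-3-methyl-6,7-dihydro-4H-furo[3,2-c]pyran-4-one
Product: 10 racemic 1-(2-{2-[4-(benzyloxy)phenyl]-2-hydroxyethyl}-4-methylfuran-3-yl)ethan-1-one, via lithium hemiketalate 9 (not isolated)
Conditions: MeLi (1.1 equiv), THF, −78 °C; aq NH4Cl at −78 °C
Reagents that add atoms: methyllithium, [Li]C
Why: Mono-addition of an organolithium to a lactone: at −78 °C the tetrahedral lithium hemiketalate 9 should persist until the cold quench and so shield the carbonyl from a second equivalent, as in the conversion of dihydroisocoumarins into lactols; 10 is used crude because it can equilibrate with its cyclic hemiketal.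

Step 4
Reactants: 10 racemic 1-(2-{2-[4-(benzyloxy)phenyl]-2-hydroxyethyl}-4-methylfuran-3-yl)ethan-1-one
Product: 11 2-(3-acetyl-4-methylfuran-2-yl)-1-[4-(benzyloxy)phenyl]ethan-1-one
Conditions: Dess–Martin periodinane (1.2 equiv), CH2Cl2, 0 °C → rt
Reagents that add atoms: none
Why: Dess–Martin oxidation of the benzylic secondary alcohol under near-neutral conditions should give the 1,5-diketone without the strong acid that would close this ene-1,5-dione to a pyrylium salt, and it removes the only stereocentre.

Step 5
Reactants: 11 2-(3-acetyl-4-methylfuran-2-yl)-1-[4-(benzyloxy)phenyl]ethan-1-one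
Product: 14 6-[4-(benzyloxy)phenyl]-3-methyl-1-benzofuran-4-ol, via aldol adduct 12 (not isolated), via dienone 13 (not isolated)
Conditions: KOH (3 equiv), EtOH, 70 °C, argon; then aq HCl
Reagents that add atoms: none
Why: Base reversibly deprotonates both ketones; the small equilibrium share of the acetyl methyl enolate adds to the still-neutral aroyl carbonyl to give aldol 12, E1cB loss of water gives dienone 13, and removal of a C7 proton converts this keto tautomer into the phenoxide of 14, which makes the sequence irreversible. The closest known reaction is the base-mediated cyclodehydration of 2-acetyl-deoxybenzoins and related 1,5-diketones to 3-aryl-1-naphthols, the laboratory counterpart of polyketide aldol aromatisation. The benzene ring closes in a 6-(enolendo)-exo-trig mode across the furan C2–C3 edge, which holds the two carbonyl arms cis and coplanar. No stereocentre survives, since the carbinol carbon of 12 becomes the sp2 carbon C6. The step needs chemoselectivity between two enolisable sites, and ring size secures it: the furfurylic methylene is deprotonated first but has no productive partner (C-attack on the acetyl carbonyl would need a cyclobutanol and O-attack gives a pyranol that reverts under base), so that enolate merely waits, while the protic medium keeps part of the aroyl ketone un-enolised as the electrophile. Strong acid is avoided because it would divert the ene-1,5-dione to a pyrylium salt.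

Step 6
Reactants: 14 6-[4-(benzyloxy)phenyl]-3-methyl-1-benzofuran-4-ol
Product: 15 6-[4-(benzyloxy)phenyl]-3-methyl-1-benzofuran-4,7-dione
Conditions: (KSO3)2NO (2.5 equiv), KH2PO4, acetone/H2O, rt
Reagents that add atoms: potassium nitrosodisulfonate (Fremy's salt), [K+].[K+].[O]N(S(=O)(=O)[O-])S(=O)(=O)[O-]
Why: Teuber oxidation: two equivalents of the nitroxyl radical oxidise a phenol with a free para position to the para-quinone, here at C7, under buffered conditions that should leave the benzyl ether and the furan ring untouched.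

Step 7
Reactants: 15 6-[4-(benzyloxy)phenyl]-3-methyl-1-benzofuran-4,7-dione
Product: 17 6-[4-(benzyloxy)phenyl]-4,7-dimethoxy-3-methyl-1-benzofuran, via hydroquinone 16 (not isolated)
Conditions: Na2S2O4, THF/H2O, rt; then KOH, Me2SO4, n-Bu4NBr (cat.), rt
Reagents that add atoms: dimethyl sulfate, COS(=O)(=O)OC
Why: One-pot reductive methylation: dithionite reduces the quinone to hydroquinone 16, whose bis-phenoxide is methylated at once under phase-transfer Williamson conditions, so the air-sensitive hydroquinone is not handled.

Step 8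
Reactants: 17 6-[4-(benzyloxy)phenyl]-4,7-dimethoxy-3-methyl-1-benzofuran
Product: 19 2-{6-[4-(benzyloxy)phenyl]-4,7-dimethoxy-3-methyl-1-benzofuran-2-yl}ethan-1-ol, via 2-lithiobenzofuran 18 (not isolated)
Conditions: n-BuLi (1.1 equiv), THF, −78 °C; then oxirane, −78 °C → rt; aq NH4Cl
Reagents that add atoms: oxirane, C1CO1
Why: Heteroaryllithium–epoxide alkylation: C2–H, alpha to the ring oxygen, is the most acidic proton of a 3-substituted benzofuran and should be removed by n-BuLi at −78 °C in preference to C5–H or the benzylic ether protons, and 18 opens oxirane to install the two-carbon hydroxyethyl chain.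

Step 9
Reactants: 19 2-{6-[4-(benzyloxy)phenyl]-4,7-dimethoxy-3-methyl-1-benzofuran-2-yl}ethan-1-ol
Product: 21 2-{6-[4-(benzyloxy)phenyl]-4,7-dimethoxy-3-methyl-1-benzofuran-2-yl}acetic acid, via aldehyde 20 (not isolated)
Conditions: TEMPO (0.2 equiv), PhI(OAc)2 (2.2 equiv), MeCN/H2O (1:1), rt
Reagents that add atoms: water, O
Why: Nitroxyl-catalysed oxidation with PhI(OAc)2 in aqueous acetonitrile takes the primary alcohol through aldehyde 20 and its hydrate to the acid under chlorine-free, near-neutral conditions that should spare the dimethoxyarene, the furan ring and the benzyl ether.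

Step 10
Reactants: 21 2-{6-[4-(benzyloxy)phenyl]-4,7-dimethoxy-3-methyl-1-benzofuran-2-yl}acetic acid
Product: 22 methyl 2-{6-[4-(benzyloxy)phenyl]-4,7-dimethoxy-3-methyl-1-benzofuran-2-yl}acetate
Conditions: MeOH, H2SO4 (cat.), 60 °C
Reagents that add atoms: methanol, CO
Why: Fischer esterification of an unhindered arylacetic acid in methanol; the aryl methyl ethers, the benzyl ether and the 2,3-disubstituted benzofuran tolerate catalytic acid.

Step 11
Reactants: 22 methyl 2-{6-[4-(benzyloxy)phenyl]-4,7-dimethoxy-3-methyl-1-benzofuran-2-yl}acetate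
Product: 23 phenylcandilide B (methyl 2-[6-(4-hydroxyphenyl)-4,7-dimethoxy-3-methyl-1-benzofuran-2-yl]acetate)
Conditions: H2 (1 atm), Pd/C, EtOAc/MeOH, rt
Reagents that add atoms: none
Why: Hydrogenolysis of the benzyl aryl ether over Pd/C at ambient pressure is far faster than reduction of the tetrasubstituted furan double bond or of the ester and frees the phenol of the target.

**Compound list**

1 | ethyl acetoacetate | CCOC(=O)CC(C)=O | starting material
2 | chloroacetone | CC(=O)CCl | starting material
3 | racemic ethyl 4-hydroxy-2,4-dimethyl-4,5-dihydrofuran-3-carboxylate | CCOC(=O)C1=C(C)OCC1(C)O | intermediate (not isolated)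
4 | ethyl 2,4-dimethylfuran-3-carboxylate | CCOC(=O)c1c(C)coc1C | intermediate
5 | 4-(benzyloxy)benzaldehyde | O=Cc1ccc(OCc2ccccc2)cc1 | starting material
6 | ethyl 2-(lithiomethyl)-4-methylfuran-3-carboxylate | CCOC(=O)c1c(C)coc1C[Li] | intermediate (not isolated)
7 | racemic lithium 1-[4-(benzyloxy)phenyl]-2-[3-(ethoxycarbonyl)-4-methylfuran-2-yl]ethan-1-olate | CCOC(=O)c1c(C)coc1CC([O-])c1ccc(OCc2ccccc2)cc1.[Li+] | intermediate (not isolated)
8 | racemic 6-[4-(benzyloxy)phenyl]-3-methyl-6,7-dihydro-4H-furo[3,2-c]pyran-4-one | Cc1coc2c1C(=O)OC(c1ccc(OCc3ccccc3)cc1)C2 | intermediate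
9 | lithium 6-[4-(benzyloxy)phenyl]-3,4-dimethyl-6,7-dihydro-4H-furo[3,2-c]pyran-4-olate (mixture of racemic diastereomers) | Cc1coc2c1C(C)([O-])OC(c1ccc(OCc3ccccc3)cc1)C2.[Li+] | intermediate (not isolated)
10 | racemic 1-(2-{2-[4-(benzyloxy)phenyl]-2-hydroxyethyl}-4-methylfuran-3-yl)ethan-1-one | CC(=O)c1c(C)coc1CC(O)c1ccc(OCc2ccccc2)cc1 | intermediate
11 | 2-(3-acetyl-4-methylfuran-2-yl)-1-[4-(benzyloxy)phenyl]ethan-1-one | CC(=O)c1c(C)coc1CC(=O)c1ccc(OCc2ccccc2)cc1 | intermediate
12 | racemic 6-[4-(benzyloxy)phenyl]-6-hydroxy-3-methyl-6,7-dihydro-1-benzofuran-4(5H)-one | Cc1coc2c1C(=O)CC(O)(c1ccc(OCc3ccccc3)cc1)C2 | intermediate (not isolated)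
13 | 6-[4-(benzyloxy)phenyl]-3-methyl-1-benzofuran-4(7H)-one | Cc1coc2c1C(=O)C=C(c1ccc(OCc3ccccc3)cc1)C2 | intermediate (not isolated)
14 | 6-[4-(benzyloxy)phenyl]-3-methyl-1-benzofuran-4-ol | Cc1coc2cc(-c3ccc(OCc4ccccc4)cc3)cc(O)c12 | intermediate
15 | 6-[4-(benzyloxy)phenyl]-3-methyl-1-benzofuran-4,7-dione | Cc1coc2c1C(=O)C=C(c1ccc(OCc3ccccc3)cc1)C2=O | intermediate
16 | 6-[4-(benzyloxy)phenyl]-3-methyl-1-benzofuran-4,7-diol | Cc1coc2c(O)c(-c3ccc(OCc4ccccc4)cc3)cc(O)c12 | intermediate (not isolated)
17 | 6-[4-(benzyloxy)phenyl]-4,7-dimethoxy-3-methyl-1-benzofuran | Cc1coc2c(OC)c(-c3ccc(OCc4ccccc4)cc3)cc(OC)c12 | intermediate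
18 | {6-[4-(benzyloxy)phenyl]-4,7-dimethoxy-3-methyl-1-benzofuran-2-yl}lithium | [Li]c1oc2c(OC)c(-c3ccc(OCc4ccccc4)cc3)cc(OC)c2c1C | intermediate (not isolated)
19 | 2-{6-[4-(benzyloxy)phenyl]-4,7-dimethoxy-3-methyl-1-benzofuran-2-yl}ethan-1-ol | OCCc1oc2c(OC)c(-c3ccc(OCc4ccccc4)cc3)cc(OC)c2c1C | intermediate
20 | 2-{6-[4-(benzyloxy)phenyl]-4,7-dimethoxy-3-methyl-1-benzofuran-2-yl}acetaldehyde | O=CCc1oc2c(OC)c(-c3ccc(OCc4ccccc4)cc3)cc(OC)c2c1C | intermediate (not isolated)
21 | 2-{6-[4-(benzyloxy)phenyl]-4,7-dimethoxy-3-methyl-1-benzofuran-2-yl}acetic acid | OC(=O)Cc1oc2c(OC)c(-c3ccc(OCc4ccccc4)cc3)cc(OC)c2c1C | intermediate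
22 | methyl 2-{6-[4-(benzyloxy)phenyl]-4,7-dimethoxy-3-methyl-1-benzofuran-2-yl}acetate | COC(=O)Cc1oc2c(OC)c(-c3ccc(OCc4ccccc4)cc3)cc(OC)c2c1C | intermediate
23 | phenylcandilide B, methyl 2-[6-(4-hydroxyphenyl)-4,7-dimethoxy-3-methyl-1-benzofuran-2-yl]acetate | COC(=O)Cc1oc2c(OC)c(-c3ccc(O)cc3)cc(OC)c2c1C | target

**Step count and risks**

Total step count: 11. Longest linear sequence: 11 steps (from 1 and 2; aldehyde 5 is purchased).

Steps most likely to fail:

1. Step 3, mono-addition of MeLi to lactone 8. The tetrahedral intermediate may collapse early and take up a second equivalent, or the furfurylic methylene may be deprotonated and the carboxylate lost by β-elimination. The fallback sets out from 8. Ring-opening aminolysis with the aluminium amide from AlMe3 and MeNH(OMe)·HCl (CH2Cl2, 0 °C → rt) should give the hydroxy Weinreb amide racemic 2-{2-[4-(benzyloxy)phenyl]-2-hydroxyethyl}-N-methoxy-N,4-dimethylfuran-3-carboxamide F1. MeMgBr (3 equiv, THF, 0 °C), which adds only once to an N-methoxy-N-methylamide, should then deliver hydroxy ketone 10, where the route is rejoined.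

2. Step 2, lateral lithiation, aldol addition and lactonisation. Ring metalation at C5 may compete, the lithiated ester may undergo Claisen-type self-condensation with unreacted 4, or the ethoxide set free may open the lactone by β-elimination to a styryl acid. The fallback sets out from 4. Saponification (LiOH, THF/H2O, 50 °C) should give 2,4-dimethylfuran-3-carboxylic acid F2. LiN(i-Pr)2 (2.2 equiv, THF, −78 → 0 °C) should then form the dianion lithium 2-(lithiomethyl)-4-methylfuran-3-carboxylate F3, in which the carboxylate directs metalation to the neighbouring methyl group and no electrophilic ester remains. Addition of 5 and acidic work-up should give racemic 2-{2-[4-(benzyloxy)phenyl]-2-hydroxyethyl}-4-methylfuran-3-carboxylic acid F4. Carbodiimide lactonisation (EDC·HCl, DMAP, CH2Cl2) comes back to the route at lactone 8.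

3. Step 6, nitroxyl oxidation of phenol 14. Conversion of the lipophilic phenol in the aqueous medium may be poor, and oxidation at the ortho carbon C5 or radical coupling of the aryloxyl intermediate may compete. The fallback sets out from 14. Two-electron oxidative dearomatisation with PhI(OAc)2 (2.2 equiv) in MeOH at 0 °C should give the para-quinone monoketal 6-[4-(benzyloxy)phenyl]-7,7-dimethoxy-3-methyl-1-benzofuran-4(7H)-one F5. Zn in AcOH should reduce it, with loss of methanol, to 6-[4-(benzyloxy)phenyl]-7-methoxy-3-methyl-1-benzofuran-4-ol F6. O-Methylation (MeI, K2CO3, acetone) comes back to the route at 17, so neither the free quinone nor the hydroquinone is needed.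

**Further compounds**

F1 | step 3 | racemic 2-{2-[4-(benzyloxy)phenyl]-2-hydroxyethyl}-N-methoxy-N,4-dimethylfuran-3-carboxamide | CON(C)C(=O)c1c(C)coc1CC(O)c1ccc(OCc2ccccc2)cc1
F2 | step 2 | 2,4-dimethylfuran-3-carboxylic acid | Cc1coc(C)c1C(=O)O
F3 | step 2 | lithium 2-(lithiomethyl)-4-methylfuran-3-carboxylate | [Li]Cc1occ(C)c1C(=O)[O-].[Li+]
F4 | step 2 | racemic 2-{2-[4-(benzyloxy)phenyl]-2-hydroxyethyl}-4-methylfuran-3-carboxylic acid | Cc1coc(CC(O)c2ccc(OCc3ccccc3)cc2)c1C(=O)O
F5 | step 6 | 6-[4-(benzyloxy)phenyl]-7,7-dimethoxy-3-methyl-1-benzofuran-4(7H)-one | Cc1coc2c1C(=O)C=C(c1ccc(OCc3ccccc3)cc1)C2(OC)OC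
F6 | step 6 | 6-[4-(benzyloxy)phenyl]-7-methoxy-3-methyl-1-benzofuran-4-ol | Cc1coc2c(OC)c(-c3ccc(OCc4ccccc4)cc3)cc(O)c12
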